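Germacrane numbering is used (ring C1–C10, lactone carbons C11–C13, C14 on C10, C15 on C4). The route rests on disconnecting the vinylic C4–C15 bond, so that the complete (R)-chlorohydrin ester is delivered last to a macrocyclic C4 alkenyl bromide. One Pd/Cu-mediated Stille coupling with an (acyloxymethyl)stannane forms this C(sp2)–C(sp3) bond with retention of the ring-trans C4=C5 geometry and leaves C14–OH free, so C14 and C15 never need differentiation. It exploits that C15 is an oxygenated methylene on an sp2 carbon of the cyclodecadiene ring, whose ester carbonyl assists Sn-to-Cu transfer. The bromolactone precursor arises from a Cr-catalysed Barbier macrocyclisation and a SeO2 oxidation.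

Key step: step 15

Remark: the target SMILES is read as a trans-fused (7R,8S) 12,8-lactone with a ring-cis C1=C10 bond, a ring-trans C4=C5 bond and an (R)-configured side chain; compounds 1, 6, 12, 22 and 25 are taken as commercial.

Step 1
Reactants: 1 tert-butyl(but-3-yn-1-yloxy)dimethylsilane
Product: 4 (3E)-6-[(tert-butyldimethylsilyl)oxy]-4-methylhex-3-en-1-ol, via alkenylalane 2 (not isolated), via lithium alanate 3 (not isolated)
Conditions: Me3Al, Cp2ZrCl2 (cat.), CH2Cl2, 0 °C to rt; evaporate; n-BuLi, THF, −78 to 0 °C; ethylene oxide, 0 °C to rt; aq. work-up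
Reagents that add atoms: trimethylaluminium C[Al](C)C; ethylene oxide C1CO1
Why: Zr-catalysed carboalumination (Negishi carboalumination) adds CH3 and Al syn with Al at the terminal carbon, and the derived alanate opens ethylene oxide with retention, so the E-trisubstituted C1=C10 alkene (C14 methyl cis to C2) should result.

Step 2
Reactants: 4 (3E)-6-[(tert-butyldimethylsilyl)oxy]-4-methylhex-3-en-1-ol
Product: 5 tert-butyl{[(3E)-6-iodo-3-methylhex-3-en-1-yl]oxy}dimethylsilane
Conditions: I2, PPh3, imidazole, CH2Cl2, 0 °C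
Reagents that add atoms: iodine II
Why: Appel-type iodination of an unhindered primary alcohol under buffered conditions should leave the silyl ether and the alkene untouched.

Step 3
Reactants: 6 3-[(4-methoxybenzyl)oxy]propanal
Product: 7 1-{[(4,4-dibromobut-3-en-1-yl)oxy]methyl}-4-methoxybenzene
Conditions: CBr4, PPh3, Zn, CH2Cl2, rt (ylide pre-formed); then 6, 0 °C to rt
Reagents that add atoms: carbon tetrabromide BrC(Br)(Br)Br
Why: Ramirez (Corey–Fuchs) dibromo-olefination of an unhindered aldehyde, with zinc keeping the medium free of acid so that the PMB ether survives.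

Step 4
Reactants: 5 tert-butyl{[(3E)-6-iodo-3-methylhex-3-en-1-yl]oxy}dimethylsilane; 7 1-{[(4,4-dibromobut-3-en-1-yl)oxy]methyl}-4-methoxybenzene
Product: 9 tert-butyl({(3E,7Z)-7-bromo-10-[(4-methoxybenzyl)oxy]-3-methyldeca-3,7-dien-1-yl}oxy)dimethylsilane, via alkylzinc iodide 8 (not isolated)
Conditions: 5, Zn dust, LiCl, THF, 40 °C; then added slowly to 7 (1.3 equiv), PdCl2(DPEphos) (5 mol%), THF/DMF, 0 °C to rt
Reagents that add atoms: none
Why: trans-selective Negishi monoalkylation of a 1,1-dibromoalkene, in which Pd inserts first into the less hindered C–Br bond trans to the C6 chain, should place C3 trans to C6 and leave the Z-bromide at C4, while slow addition of 8 to excess 7 limits double alkylation.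

Step 5
Reactants: 9 tert-butyl({(3E,7Z)-7-bromo-10-[(4-methoxybenzyl)oxy]-3-methyldeca-3,7-dien-1-yl}oxy)dimethylsilane
Product: 10 (3Z,7E)-4-bromo-10-[(tert-butyldimethylsilyl)oxy]-8-methyldeca-3,7-dien-1-ol
Conditions: DDQ, CH2Cl2/pH 7 buffer, 0 °C
Reagents that add atoms: none
Why: oxidative cleavage of the PMB ether by DDQ is neutral and should spare the TBS ether, the alkenyl bromide and the trisubstituted alkene.

Step 6
Reactants: 10 (3Z,7E)-4-bromo-10-[(tert-butyldimethylsilyl)oxy]-8-methyldeca-3,7-dien-1-ol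
Product: 11 (3Z,7E)-4-bromo-10-[(tert-butyldimethylsilyl)oxy]-8-methyldeca-3,7-dienal
Conditions: Dess–Martin periodinane, NaHCO3, CH2Cl2, 0 °C; used crude
Reagents that add atoms: none
Why: buffered Dess–Martin oxidation gives the β,γ-unsaturated aldehyde without base or acid strong enough to move the double bond into conjugation.

Step 7
Reactants: 11 (3Z,7E)-4-bromo-10-[(tert-butyldimethylsilyl)oxy]-8-methyldeca-3,7-dienal; 12 methyl propiolate
Product: 14 methyl (5Z,9E)-6-bromo-12-[(tert-butyldimethylsilyl)oxy]-3-hydroxy-10-methyl-2-methylidenedodeca-5,9-dienoate (racemic at C3), via vinylalane 13 (not isolated)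
Conditions: i-Bu2AlH, NMO, THF, 0 °C; 12, 0 °C; then 11, 0 °C to rt; aq. Rochelle salt
Reagents that add atoms: none
Why: vinylalumination (hydroalumination of the propiolate to the α-alumino acrylate and its 1,2-addition to the aldehyde, an aluminium-mediated Morita–Baylis–Hillman-type reaction) is non-basic and should not isomerise the β,γ-unsaturated aldehyde; the new carbinol centre is racemic and is removed in step 8.

Step 8
Reactants: 14 methyl (5Z,9E)-6-bromo-12-[(tert-butyldimethylsilyl)oxy]-3-hydroxy-10-methyl-2-methylidenedodeca-5,9-dienoate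
Product: 15 methyl (2Z,5Z,9E)-6-bromo-2-(bromomethyl)-12-[(tert-butyldimethylsilyl)oxy]-10-methyldodeca-2,5,9-trienoate
Conditions: NBS, Me2S, CH2Cl2, −20 °C to rt
Reagents that add atoms: N-bromosuccinimide O=C1CCC(=O)N1Br
Why: Corey–Kim-type activation of the allylic alcohol followed by SN2′ attack of bromide gives the transposed primary allylic bromide with the usual Z geometry (chain trans to the ester).

Step 9
Reactants: 15 methyl (2Z,5Z,9E)-6-bromo-2-(bromomethyl)-12-[(tert-butyldimethylsilyl)oxy]-10-methyldodeca-2,5,9-trienoate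
Product: 16 methyl (2Z,5Z,9E)-6-bromo-2-(bromomethyl)-12-hydroxy-10-methyldodeca-2,5,9-trienoate
Conditions: aq. HF (48%), MeCN, 0 °C
Reagents that add atoms: none
Why: acidic fluoride desilylation of a primary TBS ether avoids nucleophilic amines or basic fluoride that would attack the allylic bromide.

Step 10
Reactants: 16 methyl (2Z,5Z,9E)-6-bromo-2-(bromomethyl)-12-hydroxy-10-methyldodeca-2,5,9-trienoate
Product: 17 methyl (2Z,5Z,9E)-6-bromo-2-(bromomethyl)-10-methyl-12-oxododeca-2,5,9-trienoate
Conditions: Dess–Martin periodinane, NaHCO3, CH2Cl2, 0 °C; used at once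
Reagents that add atoms: none
Why: buffered Dess–Martin oxidation tolerates the allylic bromide and delivers the sensitive β,γ-unsaturated C8 aldehyde for immediate cyclisation.

Step 11
Reactants: 17 methyl (2Z,5Z,9E)-6-bromo-2-(bromomethyl)-10-methyl-12-oxododeca-2,5,9-trienoate
Product: 20 (3aR,5Z,9E,11aS)-6-bromo-10-methyl-3-methylidene-3a,4,7,8,11,11a-hexahydrocyclodeca[b]furan-2(3H)-one, via silyl ether 18 (not isolated), via hydroxy ester 19 (not isolated)
Conditions: CrCl2 (20 mol%), chiral tridentate carbazole bis(oxazoline) ligand (22 mol%), i-Pr2NEt (cat.), Mn, TMSCl, THF, rt, syringe-pump addition of 17 (about 2 mM); then 1 M HCl/THF; PPTS (cat.), CH2Cl2, rt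
Reagents that add atoms: none
Why: catalytic asymmetric Nozaki–Hiyama–Kishi (Barbier-type) 2-(alkoxycarbonyl)allylation, an established ring closure for germacranolides, forms C7–C8 through a chair-like transition state in which the ligand antipode is chosen for Re-face attack on the C8 aldehyde (8S); the anti arrangement imposed by the E,E-macrocycle should set C7 (R), and acid closes the trans-fused lactone (the alkenyl bromide is inert to Cr(II) without Ni).

Step 12
Reactants: 20 (3aR,5Z,9E,11aS)-6-bromo-10-methyl-3-methylidene-3a,4,7,8,11,11a-hexahydrocyclodeca[b]furan-2(3H)-one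
Product: 21 (3aR,5Z,9E,11aS)-6-bromo-10-(hydroxymethyl)-3-methylidene-3a,4,7,8,11,11a-hexahydrocyclodeca[b]furan-2(3H)-one (C1=C10 now ring-cis)
Conditions: SeO2 (0.5 equiv), t-BuOOH, CH2Cl2, rt
Reagents that add atoms: selenium dioxide O=[Se]=O; tert-butyl hydroperoxide CC(C)(C)OO
Why: Riley-type allylic oxidation (ene reaction at C1 with loss of a C14 hydrogen, then [2,3]-sigmatropic shift) places the new CH2OH trans to C2, which is the ring-cis C1=C10 geometry of the target and the known outcome for C14 methyl groups of 1(10)-E germacranolides; the bromo-alkene and the methylene lactone are too electron-poor to react.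

Step 13
Reactants: 22 methyl (2S)-2-methyloxirane-2-carboxylate
Product: 24 (2R)-3-chloro-2-hydroxy-2-methylpropanoic acid, via chlorohydrin methyl ester 23 (not isolated)
Conditions: conc. aq. HCl, 0 °C to rt, then 60 °C
Reagents that add atoms: hydrogen chloride Cl; water O
Why: acid-mediated epoxide opening by chloride at the unhindered CH2 (not at the quaternary α-carbonyl carbon) leaves the C2 centre untouched (the descriptor changes from S to R only through priorities), and acidic ester hydrolysis avoids base that would re-close the epoxide.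

Step 14
Reactants: 24 (2R)-3-chloro-2-hydroxy-2-methylpropanoic acid; 25 (tributylstannyl)methanol
Product: 26 (tributylstannyl)methyl (2R)-3-chloro-2-hydroxy-2-methylpropanoate
Conditions: DCC, DMAP (cat.), CH2Cl2, 0 °C to rt
Reagents that add atoms: none
Why: Steglich esterification acylates the primary stannylmethanol selectively because the tertiary hydroxyl of the acid is too hindered to compete.

Step 15
Reactants: 21 (3aR,5Z,9E,11aS)-6-bromo-10-(hydroxymethyl)-3-methylidene-3a,4,7,8,11,11a-hexahydrocyclodeca[b]furan-2(3H)-one; 26 (tributylstannyl)methyl (2R)-3-chloro-2-hydroxy-2-methylpropanoate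
Product: 27 [(3aR,5Z,9E,11aS)-10-(hydroxymethyl)-3-methylidene-2-oxo-2,3,3a,4,7,8,11,11a-octahydrocyclodeca[b]furan-6-yl]methyl (2R)-3-chloro-2-hydroxy-2-methylpropanoate (target)
Conditions: Pd2(dba)3 (5 mol%), P(2-furyl)3 (20 mol%), CuI (20 mol%), NMP, 45–60 °C
Reagents that add atoms: none
Why: Stille cross-coupling in which Pd(0) inserts into the C4–Br bond with retention, the ester carbonyl of 26 chelates Cu(I) and promotes selective Sn-to-Cu-to-Pd transfer of the acyloxymethyl group over butyl, and reductive elimination forms the C4–C15 bond. The closest known reaction types are the Pd-catalysed hydroxymethylation and alkoxymethylation of alkenyl halides with α-oxygenated methylstannanes and the Cu-assisted coupling of α-acyloxyalkylstannanes. No ring is closed and no stereocentre is formed; the ring-trans C4=C5 geometry from step 4, C7, C8 and the side-chain centre are carried through unchanged. The step needs chemoselectivity for the alkenyl bromide over the free C14 alcohol, the alkyl chloride, the tertiary alcohol and the methylene lactone, which the neutral, base- and fluoride-free medium should secure (no epoxide from the chlorohydrin, no conjugate addition). It also needs transmetalation to outrun transannular Heck insertion of the C4–Pd bond into C1=C10 and ionisation of the product allylic ester, for which copper co-catalysis, a weakly donating phosphine and moderate temperature are chosen.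

Compound list
1 | tert-butyl(but-3-yn-1-yloxy)dimethylsilane | C#CCCO[Si](C)(C)C(C)(C)C | starting material
2 | [(1E)-4-[(tert-butyldimethylsilyl)oxy]-2-methylbut-1-en-1-yl]dimethylalane | C[Al](C)/C=C(\C)CCO[Si](C)(C)C(C)(C)C | intermediate
3 | lithium butyl{(1E)-4-[(tert-butyldimethylsilyl)oxy]-2-methylbut-1-en-1-yl}dimethylalanate | [Li+].CCCC[Al-](C)(C)/C=C(\C)CCO[Si](C)(C)C(C)(C)C | intermediate
4 | (3E)-6-[(tert-butyldimethylsilyl)oxy]-4-methylhex-3-en-1-ol | OCC/C=C(\C)CCO[Si](C)(C)C(C)(C)C | intermediate
5 | tert-butyl{[(3E)-6-iodo-3-methylhex-3-en-1-yl]oxy}dimethylsilane | ICC/C=C(\C)CCO[Si](C)(C)C(C)(C)C | intermediate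
6 | 3-[(4-methoxybenzyl)oxy]propanal | COc1ccc(COCCC=O)cc1 | starting material
7 | 1-{[(4,4-dibromobut-3-en-1-yl)oxy]methyl}-4-methoxybenzene | COc1ccc(COCCC=C(Br)Br)cc1 | intermediate
8 | {(3E)-6-[(tert-butyldimethylsilyl)oxy]-4-methylhex-3-en-1-yl}zinc iodide | I[Zn]CC/C=C(\C)CCO[Si](C)(C)C(C)(C)C | intermediate
9 | tert-butyl({(3E,7Z)-7-bromo-10-[(4-methoxybenzyl)oxy]-3-methyldeca-3,7-dien-1-yl}oxy)dimethylsilane | COc1ccc(COCC/C=C(Br)/CC/C=C(\C)CCO[Si](C)(C)C(C)(C)C)cc1 | intermediate
10 | (3Z,7E)-4-bromo-10-[(tert-butyldimethylsilyl)oxy]-8-methyldeca-3,7-dien-1-ol | OCC/C=C(Br)/CC/C=C(\C)CCO[Si](C)(C)C(C)(C)C | intermediate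
11 | (3Z,7E)-4-bromo-10-[(tert-butyldimethylsilyl)oxy]-8-methyldeca-3,7-dienal | O=CC/C=C(Br)/CC/C=C(\C)CCO[Si](C)(C)C(C)(C)C | intermediate
12 | methyl propiolate (methyl prop-2-ynoate) | C#CC(=O)OC | starting material
13 | methyl 2-(diisobutylalumanyl)prop-2-enoate | C=C(C(=O)OC)[Al](CC(C)C)CC(C)C | intermediate
14 | methyl (5Z,9E)-6-bromo-12-[(tert-butyldimethylsilyl)oxy]-3-hydroxy-10-methyl-2-methylidenedodeca-5,9-dienoate (racemic at C3) | COC(=O)C(=C)C(O)C/C=C(Br)/CC/C=C(\C)CCO[Si](C)(C)C(C)(C)C | intermediate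
15 | methyl (2Z,5Z,9E)-6-bromo-2-(bromomethyl)-12-[(tert-butyldimethylsilyl)oxy]-10-methyldodeca-2,5,9-trienoate | COC(=O)/C(CBr)=C/C/C=C(Br)/CC/C=C(\C)CCO[Si](C)(C)C(C)(C)C | intermediate
16 | methyl (2Z,5Z,9E)-6-bromo-2-(bromomethyl)-12-hydroxy-10-methyldodeca-2,5,9-trienoate | COC(=O)/C(CBr)=C/C/C=C(Br)/CC/C=C(\C)CCO | intermediate
17 | methyl (2Z,5Z,9E)-6-bromo-2-(bromomethyl)-10-methyl-12-oxododeca-2,5,9-trienoate | COC(=O)/C(CBr)=C/C/C=C(Br)/CC/C=C(\C)CC=O | intermediate
18 | methyl 2-{(1R,3Z,7E,10S)-4-bromo-8-methyl-10-[(trimethylsilyl)oxy]cyclodeca-3,7-dien-1-yl}prop-2-enoate | C[Si](C)(C)O[C@H]1C/C(C)=C/CC/C(Br)=C/C[C@@H]1C(=C)C(=O)OC | intermediate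
19 | methyl 2-[(1R,3Z,7E,10S)-4-bromo-10-hydroxy-8-methylcyclodeca-3,7-dien-1-yl]prop-2-enoate | O[C@H]1C/C(C)=C/CC/C(Br)=C/C[C@@H]1C(=C)C(=O)OC | intermediate
20 | (3aR,5Z,9E,11aS)-6-bromo-10-methyl-3-methylidene-3a,4,7,8,11,11a-hexahydrocyclodeca[b]furan-2(3H)-one (trans-fused; C1=C10 ring-trans, C4=C5 ring-trans) | C=C1C(=O)O[C@H]2C/C(C)=C/CC/C(Br)=C/C[C@H]12 | intermediate
21 | (3aR,5Z,9E,11aS)-6-bromo-10-(hydroxymethyl)-3-methylidene-3a,4,7,8,11,11a-hexahydrocyclodeca[b]furan-2(3H)-one (C1=C10 ring-cis, C4=C5 ring-trans) | C=C1C(=O)O[C@H]2C/C(CO)=C\CC/C(Br)=C/C[C@H]12 | intermediate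
22 | methyl (2S)-2-methyloxirane-2-carboxylate | COC(=O)[C@@]1(C)OC1 | starting material
23 | methyl (2R)-3-chloro-2-hydroxy-2-methylpropanoate | COC(=O)[C@@](C)(O)CCl | intermediate
24 | (2R)-3-chloro-2-hydroxy-2-methylpropanoic acid | OC(=O)[C@@](C)(O)CCl | intermediate
25 | (tributylstannyl)methanol | CCCC[Sn](CCCC)(CCCC)CO | starting material
26 | (tributylstannyl)methyl (2R)-3-chloro-2-hydroxy-2-methylpropanoate | CCCC[Sn](CCCC)(CCCC)COC(=O)[C@@](C)(O)CCl | intermediate
27 | [(3aR,5Z,9E,11aS)-10-(hydroxymethyl)-3-methylidene-2-oxo-2,3,3a,4,7,8,11,11a-octahydrocyclodeca[b]furan-6-yl]methyl (2R)-3-chloro-2-hydroxy-2-methylpropanoate | C=C1C(=O)O[C@H]2C/C(CO)=C\CC/C(COC(=O)[C@@](C)(O)CCl)=C/C[C@H]12 | target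

Total step count: 15. Longest linear sequence: 12 steps (steps 1, 2, 4, 5, 6, 7, 8, 9, 10, 11, 12, 15).

Steps most likely to fail

Step 11. The chiral chromium complex may give poor facial selection at the C8 aldehyde or a poor trans/cis ratio, and intermolecular allylation may compete under the dilution a ten-membered ring needs. Fallback: setting out from 17, the ring is closed without a chiral ligand with stoichiometric CrCl2 in THF/DMF at high dilution, where the E,E-macrocycle alone should still favour the trans ring fusion. This gives 20 as a racemate, that is together with its (3aS,11aR)-enantiomer F1. The two are separated by preparative chromatography on a chiral stationary phase, and the route is rejoined at 20.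

Step 15. Transfer of the acyloxymethyl group from tin may be slow, so that butyl transfer, protodestannylation, transannular Heck cyclisation of the C4–Pd intermediate or Pd-induced ionisation of the product allylic ester take over. Fallback: the tin reagent is replaced by a zinc reagent. Setting out from 24, chloromethyl chlorosulfate/NaHCO3/Bu4NHSO4 in CH2Cl2/water gives the chloromethyl ester F2. TESOTf/2,6-lutidine protects the tertiary alcohol as the silyl ether F3, and NaI in acetone (Finkelstein, the neopentyl-type CH2Cl being inert) gives the iodomethyl ester F4. Zinc dust in THF converts F4 into the (acyloxymethyl)zinc iodide F5, which is used in excess in a Negishi coupling with 21 (Pd(t-Bu3P)2, THF, rt) to give the triethylsilyl ether of the target F6. HF·pyridine in THF removes the silyl group, and the route is rejoined at 27.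

Step 7. The β,γ-unsaturated aldehyde 11 may isomerise to the conjugated enal, or be reduced by residual hydride, before the C–C bond forms. Fallback: the hydroxy-acrylate is built on a robust aldehyde before the bromo-alkene exists. Setting out from 6, a Morita–Baylis–Hillman reaction with methyl acrylate/DABCO gives the hydroxy ester F7, and TESOTf/2,6-lutidine gives its triethylsilyl ether F8. DDQ removes the PMB group to give the primary alcohol F9, and Dess–Martin oxidation gives the aldehyde F10. CBr4/PPh3/Zn converts F10 into the dibromoalkene F11. The trans-selective Negishi coupling of F11 with 8, as in step 4, gives the bromodiene F12. PPTS in MeOH at 0 °C removes the secondary TES group in the presence of the primary TBS ether, and the route is rejoined at 14.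

Further compounds
F1 | step 11 | (3aS,5Z,9E,11aR)-6-bromo-10-methyl-3-methylidene-3a,4,7,8,11,11a-hexahydrocyclodeca[b]furan-2(3H)-one (enantiomer of 20) | C=C1C(=O)O[C@@H]2C/C(C)=C/CC/C(Br)=C/C[C@@H]12
F2 | step 15 | chloromethyl (2R)-3-chloro-2-hydroxy-2-methylpropanoate | ClCOC(=O)[C@@](C)(O)CCl
F3 | step 15 | chloromethyl (2R)-3-chloro-2-methyl-2-[(triethylsilyl)oxy]propanoate | ClCOC(=O)[C@@](C)(O[Si](CC)(CC)CC)CCl
F4 | step 15 | iodomethyl (2R)-3-chloro-2-methyl-2-[(triethylsilyl)oxy]propanoate | ICOC(=O)[C@@](C)(O[Si](CC)(CC)CC)CCl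
F5 | step 15 | ({(2R)-3-chloro-2-methyl-2-[(triethylsilyl)oxy]propanoyl}oxymethyl)zinc iodide | I[Zn]COC(=O)[C@@](C)(O[Si](CC)(CC)CC)CCl
F6 | step 15 | [(3aR,5Z,9E,11aS)-10-(hydroxymethyl)-3-methylidene-2-oxo-2,3,3a,4,7,8,11,11a-octahydrocyclodeca[b]furan-6-yl]methyl (2R)-3-chloro-2-methyl-2-[(triethylsilyl)oxy]propanoate | C=C1C(=O)O[C@H]2C/C(CO)=C\CC/C(COC(=O)[C@@](C)(O[Si](CC)(CC)CC)CCl)=C/C[C@H]12
F7 | step 7 | methyl 3-hydroxy-5-[(4-methoxybenzyl)oxy]-2-methylidenepentanoate (racemic) | COC(=O)C(=C)C(O)CCOCc1ccc(OC)cc1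
F8 | step 7 | methyl 5-[(4-methoxybenzyl)oxy]-2-methylidene-3-[(triethylsilyl)oxy]pentanoate | COC(=O)C(=C)C(CCOCc1ccc(OC)cc1)O[Si](CC)(CC)CC
F9 | step 7 | methyl 5-hydroxy-2-methylidene-3-[(triethylsilyl)oxy]pentanoate | COC(=O)C(=C)C(CCO)O[Si](CC)(CC)CC
F10 | step 7 | methyl 2-methylidene-5-oxo-3-[(triethylsilyl)oxy]pentanoate | COC(=O)C(=C)C(CC=O)O[Si](CC)(CC)CC
F11 | step 7 | methyl 6,6-dibromo-2-methylidene-3-[(triethylsilyl)oxy]hex-5-enoate | COC(=O)C(=C)C(CC=C(Br)Br)O[Si](CC)(CC)CC
F12 | step 7 | methyl (5Z,9E)-6-bromo-12-[(tert-butyldimethylsilyl)oxy]-10-methyl-2-methylidene-3-[(triethylsilyl)oxy]dodeca-5,9-dienoate | COC(=O)C(=C)C(C/C=C(Br)/CC/C=C(\C)CCO[Si](C)(C)C(C)(C)C)O[Si](CC)(CC)CC
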